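**Retrosynthetic overview**
1. Target ← para-selective bromination (ring A, para to its OH) of 3,4,6-tribromo-2-(2-hydroxyphenoxy)phenol.
2. That bis-phenol ← reductive C–O scission and aromatisation of an o-quinone catechol spiroketal; the catechol is symmetric, so either C–O cleavage gives the same diaryl ether.
3. Spiroketal (the diaryl ether C–O bond) ← new TMSOTf-catalysed silyl-transfer spiroketalisation of a tribrominated masked o-benzoquinone with catechol bis-TMS ether.
4. Masked o-benzoquinone ← PhI(OAc)2/MeOH dearomatisation of 3,4,6-tribromo-2-methoxyphenol ← OH-directed dibromination of 3-bromo-2-methoxyphenol.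
5. Ring order: both benzene rings are bought; the only ring formed is the transient spiro-1,3-benzodioxole (step 3), which is opened again in step 4.

Assumption: the target has no stereocentre and no stable atropisomer, so it is achiral and "single enantiomer" means this one constitution; the only stereocentre on the route (transient ketal 6) is racemic and is destroyed.

**Route**

Step 1
Reactants: 1 3-bromo-2-methoxyphenol
Product: 3 3,4,6-tribromo-2-methoxyphenol, via 3,4-dibromo-2-methoxyphenol 2 (not isolated)
Conditions: Br2 (2.05 equiv), AcOH/CH2Cl2, 0 °C → rt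
Reagents that add atoms: bromine, BrBr
Why: Electrophilic aromatic bromination (SEAr) in which the free OH directs para (C4) and then ortho (C6), while the OMe, flanked by OH and Br and twisted out of conjugation, does not compete, so C5 stays H.

Step 2
Reactants: 3 3,4,6-tribromo-2-methoxyphenol
Product: 4 2,4,5-tribromo-6,6-dimethoxycyclohexa-2,4-dien-1-one
Conditions: PhI(OAc)2 (1.1 equiv), MeOH, 0 °C, 20 min; short silica plug
Reagents that add atoms: methanol, CO
Why: Hypervalent-iodine oxidative dearomatisation of a 2-methoxyphenol to a masked o-benzoquinone (o-quinone monoketal), with methanol adding at the methoxy-bearing ortho carbon where the cation is oxygen-stabilised; the three bromines suppress Diels–Alder dimerisation and no stereocentre arises.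

Step 3
Reactants: 4 2,4,5-tribromo-6,6-dimethoxycyclohexa-2,4-dien-1-one; 5 1,2-bis(trimethylsilyloxy)benzene
Product: 7 3',5',6'-tribromospiro[1,3-benzodioxole-2,1'-cyclohexa[3,5]dien]-2'-one, via mixed methyl aryl ketal 6 (not isolated)
Conditions: 5 (1.2 equiv), TMSOTf (10 mol%), CH2Cl2, −78 → −20 °C; Et3N quench
Reagents that add atoms: none
Why: Proposed new method: TMSOTf silylates one ketal OMe of 4 and expels MeOSiMe3 to give a 2-methoxy oxocarbenium (O-methylated o-quinone) whose other cationic positions (C2, C4) carry Br, so the aryl silyl ether oxygen of 5 attacks the ketal carbon (giving 6 and regenerating TMSOTf), and a second ionisation with 5-membered closure by the neighbouring OSiMe3 forms the spiro-1,3-benzodioxole, driven by two strong Si–OMe bonds and chelate entropy; the closest known reaction types are Noyori ketalisation with diol bis-silyl ethers, TMSOTf O-glycosylation of aryl silyl ethers and acid-catalysed ketal exchange of masked o-benzoquinones with alcohols; the spiro carbon carries a symmetric catecholate and is not a stereocentre.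

Step 4
Reactants: 7 3',5',6'-tribromospiro[1,3-benzodioxole-2,1'-cyclohexa[3,5]dien]-2'-one
Product: 8 3,4,6-tribromo-2-(2-hydroxyphenoxy)phenol
Conditions: Zn dust (3 equiv), AcOH/THF (1:4), 0 °C, 30 min
Reagents that add atoms: none
Why: Dissolving-metal reductive cleavage of an α-aryloxy ketone (reductive aromatisation of a quinone monoketal), in which two-electron reduction of the dienone expels one catecholate oxygen from the spiro carbon; both C–O bonds are equivalent so one diaryl ether forms, and aryl bromides are inert to Zn/AcOH at 0 °C.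

Step 5
Reactants: 8 3,4,6-tribromo-2-(2-hydroxyphenoxy)phenol
Product: 9 3,4,6-tribromo-2-(5-bromo-2-hydroxyphenoxy)phenol
Conditions: NBS (1.0 equiv), MeCN, −20 → 0 °C
Reagents that add atoms: N-bromosuccinimide, O=C1CCC(=O)N1Br
Why: Electrophilic aromatic bromination (SEAr) para to the free OH of the electron-rich ring A (OH outranks the aryloxy group as director), while ring B has only one deactivated C–H flanked by two bromines; one equivalent at low temperature limits ortho over-bromination.

**Compound list**
1 | 3-bromo-2-methoxyphenol | COc1c(O)cccc1Br | starting material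
2 | 3,4-dibromo-2-methoxyphenol | COc1c(O)ccc(Br)c1Br | intermediate
3 | 3,4,6-tribromo-2-methoxyphenol | COc1c(O)c(Br)cc(Br)c1Br | intermediate
4 | 2,4,5-tribromo-6,6-dimethoxycyclohexa-2,4-dien-1-one | COC1(OC)C(Br)=C(Br)C=C(Br)C1=O | intermediate
5 | 1,2-bis(trimethylsilyloxy)benzene | C[Si](C)(C)Oc1ccccc1O[Si](C)(C)C | starting material
6 | 2,4,5-tribromo-6-methoxy-6-[2-(trimethylsilyloxy)phenoxy]cyclohexa-2,4-dien-1-one (racemic) | COC1(Oc2ccccc2O[Si](C)(C)C)C(Br)=C(Br)C=C(Br)C1=O | intermediate
7 | 3',5',6'-tribromospiro[1,3-benzodioxole-2,1'-cyclohexa[3,5]dien]-2'-one | O=C1C(Br)=CC(Br)=C(Br)C12Oc3ccccc3O2 | intermediate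
8 | 3,4,6-tribromo-2-(2-hydroxyphenoxy)phenol | Oc1ccccc1Oc1c(O)c(Br)cc(Br)c1Br | intermediate
9 | 3,4,6-tribromo-2-(5-bromo-2-hydroxyphenoxy)phenol | Oc1ccc(Br)cc1Oc1c(O)c(Br)cc(Br)c1Br | target

**Totals**
Total step count: 5. Longest linear sequence: 5 steps (from 1).

**Three steps most likely to fail**

Step 3 (the proposed new step). Risks are sluggish ionisation of the electron-poor ketal, C-attack of the silyloxyarene at the ketal carbon, and redox exchange giving back 3. The fallback uses known chemistry, sets out from 3 and comes back at 8. Compound 3 is mesylated (MsCl, Et3N, CH2Cl2, 0 °C) to 3,4,6-tribromo-2-methoxyphenyl methanesulfonate F1. BBr3 (CH2Cl2, −78 → 0 °C) cleaves the methyl ether and leaves the sulfonate, giving 3,4,6-tribromo-2-hydroxyphenyl methanesulfonate F2. Chan–Lam–Evans O-arylation with (2-methoxyphenyl)boronic acid (Cu(OAc)2, pyridine, 4 Å MS, CH2Cl2, air, rt) gives 3,4,6-tribromo-2-(2-methoxyphenoxy)phenyl methanesulfonate F3. A second BBr3 demethylation gives 3,4,6-tribromo-2-(2-hydroxyphenoxy)phenyl methanesulfonate F4, and KOH in MeOH/H2O at 60 °C removes the mesylate to give 8, which continues with step 5.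

Step 2. Risks are that the electron-poor phenol oxidises slowly, that methanol attacks the bromine-bearing para carbon, or that methanol displaces a vinylic bromide of 4. The fallback sets out from 3 and comes back at 7. A Wessely oxidation (Pb(OAc)4, AcOH/CH2Cl2, rt) delivers acetate intramolecularly to the methoxy-bearing ortho carbon in a non-nucleophilic medium and gives racemic 2,3,5-tribromo-1-methoxy-6-oxocyclohexa-2,4-dien-1-yl acetate F5. Under the step 3 conditions (5, TMSOTf) its acetate ionises first, so it passes through the same mixed ketal 6 and closes to 7.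

Step 5. Risks are ortho/para mixtures or dibromination of ring A. The fallback sets out from 8 and comes back at 9. Both phenols are methylated (MeI, K2CO3, DMF) to 1,2,5-tribromo-4-methoxy-3-(2-methoxyphenoxy)benzene F6. Anisole-type bromination (NBS, MeCN, rt) then goes cleanly para to the ring A methoxy group to give 1,2,5-tribromo-3-(5-bromo-2-methoxyphenoxy)-4-methoxybenzene F7, and BBr3 (CH2Cl2, −78 °C → rt) cleaves both methyl ethers to give 9.

**Further compounds**
F1 | step 3 | 3,4,6-tribromo-2-methoxyphenyl methanesulfonate | COc1c(OS(C)(=O)=O)c(Br)cc(Br)c1Br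
F2 | step 3 | 3,4,6-tribromo-2-hydroxyphenyl methanesulfonate | Oc1c(OS(C)(=O)=O)c(Br)cc(Br)c1Br
F3 | step 3 | 3,4,6-tribromo-2-(2-methoxyphenoxy)phenyl methanesulfonate | COc1ccccc1Oc1c(OS(C)(=O)=O)c(Br)cc(Br)c1Br
F4 | step 3 | 3,4,6-tribromo-2-(2-hydroxyphenoxy)phenyl methanesulfonate | Oc1ccccc1Oc1c(OS(C)(=O)=O)c(Br)cc(Br)c1Br
F5 | step 2 | 2,3,5-tribromo-1-methoxy-6-oxocyclohexa-2,4-dien-1-yl acetate (racemic) | CC(=O)OC1(OC)C(Br)=C(Br)C=C(Br)C1=O
F6 | step 5 | 1,2,5-tribromo-4-methoxy-3-(2-methoxyphenoxy)benzene | COc1ccccc1Oc1c(OC)c(Br)cc(Br)c1Br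
F7 | step 5 | 1,2,5-tribromo-3-(5-bromo-2-methoxyphenoxy)-4-methoxybenzene | COc1ccc(Br)cc1Oc1c(OC)c(Br)cc(Br)c1Br
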